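**Assumption:** (2E,6E)-farnesyl acetate, isopentylmagnesium bromide solution and menadiol diacetate are bought as such. The target SMILES reads as 2E,7S,11R,15R,18E,22E,26E.

## Retrosynthetic overview

1. Target 22 ⇐ naphthol acetate 20 (deacetylation, oxidation) ⇐ aryl allyl ether 19 by a [1,3] O→C allyl shift. The key union is the C–O bond between O4 of naphthol 18 and C1 of the C40 allylic alcohol 16 (Mitsunobu etherification).
2. 16 ⇐ terminal alkyne 14 + Me3Al + CH2O (carboalumination fixes 2E); 14 ⇐ C35 bromide 12 + a propargyl anion.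
3. C35 chain ⇐ copper-catalysed sp3–allyl coupling (C16–C17) of the C15 stereotriad Grignard reagent (from 8) with the C20 tail acetate 5.
4. Both halves come from one allylic C–H hydroxylation product 2: the tail via bromide 3 + isopentyl Grignard 4; the triad (C7, C11, C15) via one threefold asymmetric hydrogenation of 2.
5. No ring is formed: the naphthalene bicycle is bought (menadiol diacetate 17) and the quinone is unveiled in the last step.

## Route

Step 1
Reactants: 1 (2E,6E)-3,7,11-trimethyldodeca-2,6,10-trien-1-yl acetate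
Product: 2 (2E,6E,10E)-12-hydroxy-3,7,11-trimethyldodeca-2,6,10-trien-1-yl acetate
Conditions: SeO2 (0.1 equiv), t-BuOOH (3 equiv), salicylic acid (0.1 equiv), CH2Cl2, rt
Reagents that add atoms: tert-butyl hydroperoxide CC(C)(C)OO (terminal oxygen source); selenium dioxide O=[Se]=O (oxygen carrier, catalytic)
Why: SeO2-catalysed allylic hydroxylation (ene reaction then [2,3]-sigmatropic shift) picks the (E)-methyl of the terminal gem-dimethyl alkene, while the acetate deactivates the C2=C3 alkene.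

Step 2
Reactants: 2 (2E,6E,10E)-12-hydroxy-3,7,11-trimethyldodeca-2,6,10-trien-1-yl acetate
Product: 3 (2E,6E,10E)-12-bromo-3,7,11-trimethyldodeca-2,6,10-trien-1-yl acetate
Conditions: CBr4, PPh3, CH2Cl2, −20 to 0 °C
Reagents that add atoms: carbon tetrabromide BrC(Br)(Br)Br
Why: Appel bromination is an SN2 displacement at the primary allylic carbon, so the 10E geometry and the acetate are kept.

Step 3
Reactants: 3 (2E,6E,10E)-12-bromo-3,7,11-trimethyldodeca-2,6,10-trien-1-yl acetate; 4 isopentylmagnesium bromide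
Product: 5 (2E,6E,10E)-3,7,11,15-tetramethylhexadeca-2,6,10-trien-1-yl acetate
Conditions: Li2CuCl4 (3 mol %), THF, −78 to −30 °C, slow addition of 4
Reagents that add atoms: none
Why: Copper-catalysed Grignard cross-coupling (Kochi–Schlosser type) substitutes the allylic bromide at its α-carbon at low temperature, where the allylic acetate and the ester carbonyl do not react.

Step 4
Reactants: 2 (2E,6E,10E)-12-hydroxy-3,7,11-trimethyldodeca-2,6,10-trien-1-yl acetate
Product: 6 (3S,7R,11R)-12-hydroxy-3,7,11-trimethyldodecyl acetate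
Conditions: [Ir(cod)(L)][B(C6H3-3,5-(CF3)2)4] (2 mol %), H2 (50 bar), CH2Cl2, rt; L = 2-phenyl-7-[(di-o-tolylphosphanyl)oxy]-6,7-dihydro-5H-cyclopenta[b]pyridine, the enantiomer that turns (2E,6E)-farnesol into (3S,7S)-3,7,11-trimethyldodecan-1-ol
Reagents that add atoms: none
Why: Proposed new method: a single threefold enantioface-selective hydrogenation of a 1,12-dioxygenated (2E,6E,10E)-triene by a cationic monovalent iridium pyridine–phosphinite catalyst sets C3, C7 and C11 (later C7, C11 and C15 of the target) at once. In the iridium dihydride cycle the face is chosen by where the single vinylic hydrogen sits in the ligand quadrants, and all three alkenes share the same E pattern (vinylic CH on the head side of the methyl-bearing carbon), so one catalyst hand should give the same spatial sense at all three centres, with the OAc and CH2OH groups outside the stereodetermining quadrant. The closest known reaction type is the iridium N,P-catalysed asymmetric hydrogenation of farnesol (two centres) and of single (E)-2-methylallylic alcohols; a three-centre α,ω-difunctional triene has not been shown.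

Step 5
Reactants: 6 (3S,7R,11R)-12-hydroxy-3,7,11-trimethyldodecyl acetate
Product: 7 (3S,7R,11R)-12-bromo-3,7,11-trimethyldodecyl acetate
Conditions: CBr4, PPh3, CH2Cl2, 0 °C to rt
Reagents that add atoms: carbon tetrabromide BrC(Br)(Br)Br
Why: Appel bromination of the primary alcohol does not touch the adjacent C11 stereocentre or the acetate.

Step 6
Reactants: 7 (3S,7R,11R)-12-bromo-3,7,11-trimethyldodecyl acetate
Product: 8 (3S,7R,11R)-12-bromo-3,7,11-trimethyldodecan-1-ol
Conditions: K2CO3 (0.2 equiv), MeOH, rt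
Reagents that add atoms: none
Why: Carbonate-catalysed transesterification removes the acetate while the β-branched primary bromide is too slow an SN2 substrate to react.

Step 7
Reactants: 8 (3S,7R,11R)-12-bromo-3,7,11-trimethyldodecan-1-ol; 5 (2E,6E,10E)-3,7,11,15-tetramethylhexadeca-2,6,10-trien-1-yl acetate
Product: 11 (3S,7S,11R,14E,18E,22E)-3,7,11,15,19,23,27-heptamethyloctacosa-14,18,22-trien-1-ol, via chloromagnesium alkoxide 9 (not isolated), via alkoxide Grignard reagent 10 (not isolated)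
Conditions: i-PrMgCl (1.0 equiv), THF, −20 °C; Mg, THF, 50 °C; then 5, Li2CuCl4 (5 mol %), THF, −20 to 0 °C; aq. NH4Cl
Reagents that add atoms: none
Why: The hydroxyl is masked as its magnesium alkoxide (Normant-type alkoxide Grignard reagent), and copper-catalysed allylic substitution of the prenyl-type acetate goes at the α-carbon with retention of the E geometry, because γ-attack would build a quaternary centre.

Step 8
Reactants: 11 (3S,7S,11R,14E,18E,22E)-3,7,11,15,19,23,27-heptamethyloctacosa-14,18,22-trien-1-ol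
Product: 12 (3S,7S,11R,14E,18E,22E)-1-bromo-3,7,11,15,19,23,27-heptamethyloctacosa-14,18,22-triene
Conditions: CBr4, PPh3, CH2Cl2, 0 °C
Reagents that add atoms: carbon tetrabromide BrC(Br)(Br)Br
Why: Appel bromination is neutral and leaves the three trisubstituted alkenes untouched.

Step 9
Reactants: 12 (3S,7S,11R,14E,18E,22E)-1-bromo-3,7,11,15,19,23,27-heptamethyloctacosa-14,18,22-triene
Product: 14 (6S,10R,14R,17E,21E,25E)-6,10,14,18,22,26,30-heptamethylhentriaconta-17,21,25-trien-1-yne, via silylalkyne 13 (not isolated)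
Conditions: 1-(trimethylsilyl)propyne, n-BuLi, THF, −78 °C; then 12, DMPU, −78 °C to rt; then K2CO3 (cat.), MeOH, rt
Reagents that add atoms: 1-(trimethylsilyl)propyne CC#C[Si](C)(C)C (its three carbons stay)
Why: SN2 alkylation of lithiated 1-(trimethylsilyl)propyne at its propargylic carbon adds C2–C4, and methanolysis then removes the silyl group.

Step 10
Reactants: 14 (6S,10R,14R,17E,21E,25E)-6,10,14,18,22,26,30-heptamethylhentriaconta-17,21,25-trien-1-yne
Product: 16 (2E,7S,11R,15R,18E,22E,26E)-3,7,11,15,19,23,27,31-octamethyldotriaconta-2,18,22,26-tetraen-1-ol, via alkenylalane 15 (not isolated)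
Conditions: Me3Al (2.5 equiv), Cp2ZrCl2 (0.25 equiv), CH2Cl2, 0 °C to rt; then (CH2O)n, THF, 0 °C to rt; cold 1 M HCl
Reagents that add atoms: trimethylaluminium C[Al](C)C (methyl group); paraformaldehyde as formaldehyde C=O (CH2O unit)
Why: Negishi zirconium-catalysed carboalumination adds methyl and aluminium syn across the terminal alkyne, and formaldehyde traps the alkenylalane with retention, which fixes the 2E alkene.

Step 11
Reactants: 17 2-methylnaphthalene-1,4-diyl diacetate
Product: 18 4-hydroxy-2-methylnaphthalen-1-yl acetate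
Conditions: n-BuNH2 (1.05 equiv), THF, 0 °C, Ar
Reagents that add atoms: none
Why: Chemoselective aminolysis cleaves the less hindered 4-acetate (next to C3–H) and leaves the 1-acetate, which is shielded by the 2-methyl group.

Step 12
Reactants: 16 (2E,7S,11R,15R,18E,22E,26E)-3,7,11,15,19,23,27,31-octamethyldotriaconta-2,18,22,26-tetraen-1-ol; 18 4-hydroxy-2-methylnaphthalen-1-yl acetate
Product: 19 2-methyl-4-{[(2E,7S,11R,15R,18E,22E,26E)-3,7,11,15,19,23,27,31-octamethyldotriaconta-2,18,22,26-tetraen-1-yl]oxy}naphthalen-1-yl acetate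
Conditions: PPh3, DIAD, THF, 0 °C to rt
Reagents that add atoms: none
Why: Mitsunobu etherification joins the chain and the core through the O4–C1 bond by SN2 attack of the naphthol on the primary allylic oxyphosphonium, so the 2E alkene is not touched.

Step 13
Reactants: 19 2-methyl-4-{[(2E,7S,11R,15R,18E,22E,26E)-3,7,11,15,19,23,27,31-octamethyldotriaconta-2,18,22,26-tetraen-1-yl]oxy}naphthalen-1-yl acetate
Product: 20 4-hydroxy-2-methyl-3-[(2E,7S,11R,15R,18E,22E,26E)-3,7,11,15,19,23,27,31-octamethyldotriaconta-2,18,22,26-tetraen-1-yl]naphthalen-1-yl acetate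
Conditions: BF3·OEt2 (0.3 equiv), hexane–CH2Cl2 (4:1), −45 to −20 °C, Ar
Reagents that add atoms: none
Why: Lewis-acid-promoted [1,3] O→C allyl migration of an aryl polyprenyl ether (ion-pair ortho rearrangement) delivers the primary allyl terminus to C3, the only free ortho position, and fast collapse of the tight ion pair at low temperature should keep the 2E geometry.

Step 14
Reactants: 20 4-hydroxy-2-methyl-3-[(2E,7S,11R,15R,18E,22E,26E)-3,7,11,15,19,23,27,31-octamethyldotriaconta-2,18,22,26-tetraen-1-yl]naphthalen-1-yl acetate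
Product: 22 2-methyl-3-[(2E,7S,11R,15R,18E,22E,26E)-3,7,11,15,19,23,27,31-octamethyldotriaconta-2,18,22,26-tetraen-1-yl]naphthalene-1,4-dione, via hydroquinone 21 (not isolated)
Conditions: K2CO3 (0.3 equiv), MeOH–THF, Ar, rt; then Ag2O, rt
Reagents that add atoms: none
Why: Methanolysis of the aryl acetate under argon gives the hydroquinone, which Ag2O dehydrogenates to the quinone without forming peroxide that could epoxidise it.

## Compound list

1 | (2E,6E)-3,7,11-trimethyldodeca-2,6,10-trien-1-yl acetate (farnesyl acetate) | CC(=O)OC/C=C(\C)CC/C=C(\C)CCC=C(C)C | starting material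
2 | (2E,6E,10E)-12-hydroxy-3,7,11-trimethyldodeca-2,6,10-trien-1-yl acetate | CC(=O)OC/C=C(\C)CC/C=C(\C)CC/C=C(\C)CO | intermediate
3 | (2E,6E,10E)-12-bromo-3,7,11-trimethyldodeca-2,6,10-trien-1-yl acetate | CC(=O)OC/C=C(\C)CC/C=C(\C)CC/C=C(\C)CBr | intermediate
4 | isopentylmagnesium bromide (3-methylbutylmagnesium bromide) | CC(C)CC[Mg]Br | starting material
5 | (2E,6E,10E)-3,7,11,15-tetramethylhexadeca-2,6,10-trien-1-yl acetate | CC(=O)OC/C=C(\C)CC/C=C(\C)CC/C=C(\C)CCCC(C)C | intermediate
6 | (3S,7R,11R)-12-hydroxy-3,7,11-trimethyldodecyl acetate | CC(=O)OCC[C@@H](C)CCC[C@@H](C)CCC[C@@H](C)CO | intermediate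
7 | (3S,7R,11R)-12-bromo-3,7,11-trimethyldodecyl acetate | CC(=O)OCC[C@@H](C)CCC[C@@H](C)CCC[C@@H](C)CBr | intermediate
8 | (3S,7R,11R)-12-bromo-3,7,11-trimethyldodecan-1-ol | OCC[C@@H](C)CCC[C@@H](C)CCC[C@@H](C)CBr | intermediate
9 | chloromagnesium (3S,7R,11R)-12-bromo-3,7,11-trimethyldodecan-1-olate | Cl[Mg]OCC[C@@H](C)CCC[C@@H](C)CCC[C@@H](C)CBr | intermediate
10 | chloromagnesium (3S,7R,11R)-12-(bromomagnesio)-3,7,11-trimethyldodecan-1-olate | Cl[Mg]OCC[C@@H](C)CCC[C@@H](C)CCC[C@@H](C)C[Mg]Br | intermediate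
11 | (3S,7S,11R,14E,18E,22E)-3,7,11,15,19,23,27-heptamethyloctacosa-14,18,22-trien-1-ol | OCC[C@@H](C)CCC[C@@H](C)CCC[C@@H](C)CC/C=C(\C)CC/C=C(\C)CC/C=C(\C)CCCC(C)C | intermediate
12 | (3S,7S,11R,14E,18E,22E)-1-bromo-3,7,11,15,19,23,27-heptamethyloctacosa-14,18,22-triene | BrCC[C@@H](C)CCC[C@@H](C)CCC[C@@H](C)CC/C=C(\C)CC/C=C(\C)CC/C=C(\C)CCCC(C)C | intermediate
13 | trimethyl[(6S,10R,14R,17E,21E,25E)-6,10,14,18,22,26,30-heptamethylhentriaconta-17,21,25-trien-1-yn-1-yl]silane | C[Si](C)(C)C#CCCC[C@@H](C)CCC[C@@H](C)CCC[C@@H](C)CC/C=C(\C)CC/C=C(\C)CC/C=C(\C)CCCC(C)C | intermediate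
14 | (6S,10R,14R,17E,21E,25E)-6,10,14,18,22,26,30-heptamethylhentriaconta-17,21,25-trien-1-yne | C#CCCC[C@@H](C)CCC[C@@H](C)CCC[C@@H](C)CC/C=C(\C)CC/C=C(\C)CC/C=C(\C)CCCC(C)C | intermediate
15 | dimethyl[(1E,6S,10R,14R,17E,21E,25E)-2,6,10,14,18,22,26,30-octamethylhentriaconta-1,17,21,25-tetraen-1-yl]alumane | C[Al](C)/C=C(\C)CCC[C@@H](C)CCC[C@@H](C)CCC[C@@H](C)CC/C=C(\C)CC/C=C(\C)CC/C=C(\C)CCCC(C)C | intermediate
16 | (2E,7S,11R,15R,18E,22E,26E)-3,7,11,15,19,23,27,31-octamethyldotriaconta-2,18,22,26-tetraen-1-ol | OC/C=C(\C)CCC[C@@H](C)CCC[C@@H](C)CCC[C@@H](C)CC/C=C(\C)CC/C=C(\C)CC/C=C(\C)CCCC(C)C | intermediate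
17 | 2-methylnaphthalene-1,4-diyl diacetate (menadiol diacetate) | CC(=O)Oc1cc(C)c(OC(C)=O)c2ccccc12 | starting material
18 | 4-hydroxy-2-methylnaphthalen-1-yl acetate (menadiol 1-acetate) | CC(=O)Oc1c(C)cc(O)c2ccccc12 | intermediate
19 | 2-methyl-4-{[(2E,7S,11R,15R,18E,22E,26E)-3,7,11,15,19,23,27,31-octamethyldotriaconta-2,18,22,26-tetraen-1-yl]oxy}naphthalen-1-yl acetate | CC(=O)Oc1c(C)cc(OC/C=C(\C)CCC[C@@H](C)CCC[C@@H](C)CCC[C@@H](C)CC/C=C(\C)CC/C=C(\C)CC/C=C(\C)CCCC(C)C)c2ccccc12 | intermediate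
20 | 4-hydroxy-2-methyl-3-[(2E,7S,11R,15R,18E,22E,26E)-3,7,11,15,19,23,27,31-octamethyldotriaconta-2,18,22,26-tetraen-1-yl]naphthalen-1-yl acetate | CC(=O)Oc1c(C)c(C/C=C(\C)CCC[C@@H](C)CCC[C@@H](C)CCC[C@@H](C)CC/C=C(\C)CC/C=C(\C)CC/C=C(\C)CCCC(C)C)c(O)c2ccccc12 | intermediate
21 | 2-methyl-3-[(2E,7S,11R,15R,18E,22E,26E)-3,7,11,15,19,23,27,31-octamethyldotriaconta-2,18,22,26-tetraen-1-yl]naphthalene-1,4-diol | Cc1c(C/C=C(\C)CCC[C@@H](C)CCC[C@@H](C)CCC[C@@H](C)CC/C=C(\C)CC/C=C(\C)CC/C=C(\C)CCCC(C)C)c(O)c2ccccc2c1O | intermediate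
22 | 2-methyl-3-[(2E,7S,11R,15R,18E,22E,26E)-3,7,11,15,19,23,27,31-octamethyldotriaconta-2,18,22,26-tetraen-1-yl]naphthalene-1,4-dione | CC1=C(C/C=C(\C)CCC[C@@H](C)CCC[C@@H](C)CCC[C@@H](C)CC/C=C(\C)CC/C=C(\C)CC/C=C(\C)CCCC(C)C)C(=O)c2ccccc2C1=O | target

## Step count and risks

Total step count: 14. Longest linear sequence: 11 (steps 1, 4, 5, 6, 7, 8, 9, 10, 12, 13, 14).

**Risk 1: step 4, the proposed threefold hydrogenation.** The free allylic alcohol could steer the C11 face differently or isomerise to the aldehyde, the allylic C–OAc bond could be hydrogenolysed, and the three diastereomer-forming events cannot be corrected by separation later. The fallback uses known reductions, sets out from 2 and comes back at 6.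
- TBSCl and imidazole in DMF give (2E,6E,10E)-12-[(tert-butyldimethylsilyl)oxy]-3,7,11-trimethyldodeca-2,6,10-trien-1-yl acetate F1.
- K2CO3 in MeOH frees the allylic alcohol (2E,6E,10E)-12-[(tert-butyldimethylsilyl)oxy]-3,7,11-trimethyldodeca-2,6,10-trien-1-ol F2.
- Ru(OAc)2[(R)-BINAP] (1 mol %, divalent ruthenium) under H2 (30 bar) in MeOH reduces only the allylic-alcohol C2=C3 bond, as in the geraniol-to-citronellol reduction, to (3S,6E,10E)-12-[(tert-butyldimethylsilyl)oxy]-3,7,11-trimethyldodeca-6,10-dien-1-ol F3.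
- Ac2O and pyridine give (3S,6E,10E)-12-[(tert-butyldimethylsilyl)oxy]-3,7,11-trimethyldodeca-6,10-dien-1-yl acetate F4.
- The two remaining alkenes, one purely alkyl-substituted and one a 2-methylallyl silyl ether (each a precedented substrate class for iridium N,P catalysts), are hydrogenated with the step 4 catalyst to (3S,7R,11R)-12-[(tert-butyldimethylsilyl)oxy]-3,7,11-trimethyldodecyl acetate F5.
- TBAF in THF returns 6.

**Risk 2: step 7, the alkoxide Grignard reagent and its coupling.** The chloromagnesium alkoxide may aggregate and stop magnesium insertion, or Wurtz coupling may dominate. The fallback replaces the unprotected dianion with a protect–couple–deprotect sequence; it sets out from 8 and comes back at 11.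
- TBSCl and imidazole give tert-butyl{[(3S,7R,11R)-12-bromo-3,7,11-trimethyldodecyl]oxy}dimethylsilane F6.
- Mg in THF gives (3S,7R,11R)-12-(bromomagnesio)-1-[(tert-butyldimethylsilyl)oxy]-3,7,11-trimethyldodecane F7.
- Li2CuCl4-catalysed coupling with 5 gives tert-butyl{[(3S,7S,11R,14E,18E,22E)-3,7,11,15,19,23,27-heptamethyloctacosa-14,18,22-trien-1-yl]oxy}dimethylsilane F8.
- TBAF returns 11.

**Risk 3: step 13, the [1,3] O→C allyl shift.** Partial loss of the 2E geometry through a loosened allyl cation, acid-induced chroman formation from 20, or crossover could lower yield and purity. The fallback abandons the ether and forms the C1–C2 bond directly; it sets out from 14 and comes back at 22.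
- Menadione is chloromethylated with paraformaldehyde and HCl gas in AcOH to 2-(chloromethyl)-3-methylnaphthalene-1,4-dione F9.
- Alkyne 14 is carboaluminated as in step 10 to alkenylalane 15.
- 15 is coupled with F9 by a zerovalent nickel catalyst made in the flask from NiCl2(PPh3)2 and n-BuLi (THF, rt). This known alkenylalane–chloromethylquinone coupling keeps the 2E geometry and gives 22 without the etherification, rearrangement and deprotection steps.

## Further compounds

F1 | step 4 | (2E,6E,10E)-12-[(tert-butyldimethylsilyl)oxy]-3,7,11-trimethyldodeca-2,6,10-trien-1-yl acetate | CC(=O)OC/C=C(\C)CC/C=C(\C)CC/C=C(\C)CO[Si](C)(C)C(C)(C)C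
F2 | step 4 | (2E,6E,10E)-12-[(tert-butyldimethylsilyl)oxy]-3,7,11-trimethyldodeca-2,6,10-trien-1-ol | OC/C=C(\C)CC/C=C(\C)CC/C=C(\C)CO[Si](C)(C)C(C)(C)C
F3 | step 4 | (3S,6E,10E)-12-[(tert-butyldimethylsilyl)oxy]-3,7,11-trimethyldodeca-6,10-dien-1-ol | OCC[C@@H](C)CC/C=C(\C)CC/C=C(\C)CO[Si](C)(C)C(C)(C)C
F4 | step 4 | (3S,6E,10E)-12-[(tert-butyldimethylsilyl)oxy]-3,7,11-trimethyldodeca-6,10-dien-1-yl acetate | CC(=O)OCC[C@@H](C)CC/C=C(\C)CC/C=C(\C)CO[Si](C)(C)C(C)(C)C
F5 | step 4 | (3S,7R,11R)-12-[(tert-butyldimethylsilyl)oxy]-3,7,11-trimethyldodecyl acetate | CC(=O)OCC[C@@H](C)CCC[C@@H](C)CCC[C@@H](C)CO[Si](C)(C)C(C)(C)C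
F6 | step 7 | tert-butyl{[(3S,7R,11R)-12-bromo-3,7,11-trimethyldodecyl]oxy}dimethylsilane | CC(C)(C)[Si](C)(C)OCC[C@@H](C)CCC[C@@H](C)CCC[C@@H](C)CBr
F7 | step 7 | (3S,7R,11R)-12-(bromomagnesio)-1-[(tert-butyldimethylsilyl)oxy]-3,7,11-trimethyldodecane | CC(C)(C)[Si](C)(C)OCC[C@@H](C)CCC[C@@H](C)CCC[C@@H](C)C[Mg]Br
F8 | step 7 | tert-butyl{[(3S,7S,11R,14E,18E,22E)-3,7,11,15,19,23,27-heptamethyloctacosa-14,18,22-trien-1-yl]oxy}dimethylsilane | CC(C)(C)[Si](C)(C)OCC[C@@H](C)CCC[C@@H](C)CCC[C@@H](C)CC/C=C(\C)CC/C=C(\C)CC/C=C(\C)CCCC(C)C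
F9 | step 13 | 2-(chloromethyl)-3-methylnaphthalene-1,4-dione | CC1=C(CCl)C(=O)c2ccccc2C1=O
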